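The flask is read at 20 h, 8.00 h past the last reading of either run, so the dispute is about how ring grows across that gap.

| flask | solid substrate | remark | time |
|---|---|---|---|
| maple | 0.025 M | run made earlier |  |
| larch | 0.038 M | run made earlier |  |
| flask | 0.050 M |  | 20 h |

| maple: time / h | maple: ring / % | larch: time / h | larch: ring / % |
|---|---|---|---|
| 5.00 | 4.4 | 5.00 | 3.6 |
| 6.00 | 5.9 | 6.00 | 2.5 |
| 8.00 | 8.5 | 8.00 | 5.4 |
| 10.0 | 12.8 | 10.0 | 8.2 |
| 12.0 | 17.6 | 12.0 | 11.5 |

(scatter of a reading: 0.5 percentage points)

- given per volume of solution although it is solid: solid substrate
- at the start none of the solid substrate is in solution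

1. time, not beyond 20 h, at which the flask holds most ring
2. the amount of ring, in percent of the solid substrate charged, at that time

Two of us read these runs, and we agree on one thing. Ring as a fraction of the charge reads lower in larch, the larger charge: at 12.0 h, larch over maple gives 0.653, and maple's charge over larch's gives 0.658. At 10.0 h the same two readings give 0.641, so time drops out of that ratio within the scatter, and we scale fractions from one charge to another by the charges, a gain zero order in the charge.

We part over the gain. Across its last stretches of 2.00 h, the maple run gained 2.6 percentage points, then 4.3 points, then 4.8 points. The forecast reads a climb, “The rate keeps rising”, and gives 29% at 20 h.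

I read a ramp behind a lag. The second step up is 0.5 points, the scatter of one reading, after a first of 1.7 points. So I hold the last gain constant. My ramp rate, the hourly gain of ring as a fraction of the charge, taken from maple's last stretch and scaled to the flask, is 0.0120 h⁻¹. Added to maple's last reading scaled the same way, 8.80%, it gives 18.4% at 20 h, my own figure. With a positive gain, I too put the highest ring at that time.

The simulation gives 18.6% at 20.0 h.

    starting material → ring (k = 8.60 × 10⁻⁶ s⁻¹)
    2 starting material ⇌ open dimer (K = 19.0 M⁻¹, k = 6.70 × 10⁻⁵ M⁻¹ s⁻¹)
    solid substrate ⇌ starting material, rate k3*(cs3 - [starting material]) while solid is left; crystals form when [starting material] > cs3 (solubility = 30.0 mM, k = 3.00 × 10⁻⁵ s⁻¹)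

From 10.0 h to 20 h the flask gained on average 0.0120 h⁻¹, against the ramp rate of 0.0120 h⁻¹. The forecast's climb has its region in the early hours: starting material in the flask rises 23 points from 2.00 h to 10.0 h and 7.5 points from there to 20.0 h, being made 3.22 times faster than it is used up at 6.90 h, each step taken net, and 1.20 times at 20.0 h. Now the neighbouring flask, charged with 0.020 M: scaled, the ramp rate becomes 0.0300 h⁻¹, and the reckoning gives 46.0% at 20 h. That flask reaches ring 37.2%, with solid substrate at 0% and starting material at 56.0%.

The runs come from a simulation on assumed constants, noise included.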